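Each dihydrobenzofuran is cut across C2–C3 and O1–C7a into a diarylmethane and 4-methoxybenzaldehyde. For central ring B, the doubly benzylic C3 (between C3a of ring B's benzo ring and C4 of ring C's benzo ring) is lithiated under the direction of a homochiral p-tolylsulfinyl group at C4. Addition to the aldehyde C=O forms C2–C3, and alkoxide O1 then displaces fluoride at C7a: a formal (3+2) annulation in one operation. The precursor is an open fluoro sulfinyl diarylmethane. The sulfoxide, which also sets C3, is then exchanged for magnesium to start the next cycle, so rings C, B and A arise from the same annulation.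

Key step: step 10

Remarks on the chemistry:
- Ring A carries the styryl group, ring B is central, ring C carries the 3,5-dioxygenated phenyl group. Positions follow 2,3-dihydrobenzofuran numbering (O1, C2, C3, C3a, C4 to C7, C7a).
- Assumption: the sense of induction by the sulfinyl group follows the lithium chelate model given under step 10, so that (R)-sulfur gives 3R and (S)-sulfur gives 3S. If the opposite sense were found, sulfinates 3 and 7 would exchange roles with no other change.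
- Each annulation is expected to favour the 2,3-trans ring. Any minor cis epimer at C2 would be removed by chromatography at that stage.
- Grignard reagent 2 is prepared once as a titrated stock solution; one portion serves each of the two enantiomeric sulfoxide syntheses.

Step 1
Reactants: 1 1-bromo-3-fluoro-5-methoxybenzene
Product: 2 (3-fluoro-5-methoxyphenyl)magnesium bromide (titrated THF solution, kept under argon)
Conditions: Mg turnings, I2 (cat.), THF, 40 °C
Reagents that add atoms: magnesium, [Mg]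
Why: Grignard reagent formation by insertion of magnesium into the aryl C–Br bond, which leaves the aryl fluoride and the methyl ether untouched and gives one batch for steps 2 and 4.

Step 2
Reactants: 2 (3-fluoro-5-methoxyphenyl)magnesium bromide; 3 (1S,2R,5S)-menthyl (R)-4-methylbenzenesulfinate
Product: 4 (R)-1-fluoro-3-methoxy-5-(p-tolylsulfinyl)benzene
Conditions: 2 (1.0 equiv) added to 3, toluene/THF, 0 °C; aq. NH4Cl
Reagents that add atoms: none
Why: Andersen sulfoxide synthesis, in which the aryl Grignard reagent displaces menthoxide at sulfur with inversion and so fixes the (R)-sulfur centre.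

Step 3
Reactants: 4 (R)-1-fluoro-3-methoxy-5-(p-tolylsulfinyl)benzene
Product: 6 (R)-2-fluoro-4-methoxy-6-(p-tolylsulfinyl)benzaldehyde, via arylmagnesium chloride 5 (not isolated)
Conditions: (TMP)MgCl·LiCl (TMP = 2,2,6,6-tetramethylpiperidide), THF, −30 °C; DMF; aq. NH4Cl
Reagents that add atoms: DMF, CN(C)C=O
Why: Directed ortho-magnesiation should occur at the C–H flanked by the sulfinyl group and fluorine, the most acidic and doubly directed site, and formylation follows; the amide base does not attack sulfur, so its configuration is kept.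

Step 4
Reactants: 2 (3-fluoro-5-methoxyphenyl)magnesium bromide; 7 (1R,2S,5R)-menthyl (S)-4-methylbenzenesulfinate
Product: 8 (S)-1-fluoro-3-methoxy-5-(p-tolylsulfinyl)benzene
Conditions: 2 (1.0 equiv) added to 7, toluene/THF, 0 °C; aq. NH4Cl
Reagents that add atoms: none
Why: Andersen sulfoxide synthesis with the antipodal sulfinate, inversion at sulfur giving the (S)-sulfoxide.

Step 5
Reactants: 8 (S)-1-fluoro-3-methoxy-5-(p-tolylsulfinyl)benzene
Product: 10 (S)-2-fluoro-4-methoxy-6-(p-tolylsulfinyl)benzaldehyde, via arylmagnesium chloride 9 (not isolated)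
Conditions: (TMP)MgCl·LiCl, THF, −30 °C; DMF; aq. NH4Cl
Reagents that add atoms: DMF, CN(C)C=O
Why: Same directed ortho-magnesiation and formylation as in step 3, in the enantiomeric series.

Step 6
Reactants: 4 (R)-1-fluoro-3-methoxy-5-(p-tolylsulfinyl)benzene; 11 3,5-dimethoxybenzyl bromide
Product: 14 (R)-2-(3,5-dimethoxybenzyl)-1-fluoro-5-methoxy-3-(p-tolylsulfinyl)benzene, via aryllithium 12 (not isolated), via arylzinc chloride 13 (not isolated)
Conditions: ZnCl2·2LiCl, Li(TMP), THF, −78 °C; then 11, Pd(PPh3)4 (5 mol %), 50 °C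
Reagents that add atoms: none
Why: In situ trapping metalation, in which the hindered lithium amide removes the C–H flanked by fluorine and the sulfinyl group and the zinc salt already present captures the aryllithium before it can attack sulfur or lose lithium fluoride, gives the arylzinc reagent that Negishi coupling with the benzylic bromide under zerovalent palladium catalysis needs.

Step 7
Reactants: 14 (R)-2-(3,5-dimethoxybenzyl)-1-fluoro-5-methoxy-3-(p-tolylsulfinyl)benzene; 15 4-methoxybenzaldehyde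
Product: 18 (2R,3R)-3-(3,5-dimethoxyphenyl)-6-methoxy-2-(4-methoxyphenyl)-4-[(R)-p-tolylsulfinyl]-2,3-dihydrobenzofuran, via benzylic lithium 16 (not isolated), via lithium alkoxide 17 (not isolated)
Conditions: LiN(i-Pr)2 (1.05 equiv), THF, −78 °C; 15, −78 °C; then DMPU, −78 → 60 °C
Reagents that add atoms: none
Why: Same domino as in step 10 (sulfinyl-directed benzylic lithiation, addition to the aldehyde, SNAr closure of ring C at C7a), in which the (R)-sulfinyl group should set C3 as R by the chelate model and the trans C2 centre follows from the addition transition state.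

Step 8
Reactants: 18 ring C sulfoxide; 10 (S)-2-fluoro-4-methoxy-6-(p-tolylsulfinyl)benzaldehyde
Product: 20 [(2R,3R)-3-(3,5-dimethoxyphenyl)-6-methoxy-2-(4-methoxyphenyl)-2,3-dihydrobenzofuran-4-yl][2-fluoro-4-methoxy-6-((S)-p-tolylsulfinyl)phenyl]methanol (both carbinol epimers), via arylmagnesium chloride 19 (not isolated)
Conditions: i-PrMgCl·LiCl (1.05 equiv), THF, −50 °C; then 10, −50 → 0 °C; aq. NH4Cl
Reagents that add atoms: none
Why: Sulfoxide–magnesium exchange should release the more stabilised, ortho-substituted aryl group as its Grignard reagent, which adds to the aldehyde; the new carbinol centre needs no control because step 9 removes it.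

Step 9
Reactants: 20 diaryl carbinol
Product: 21 (2R,3R)-3-(3,5-dimethoxyphenyl)-4-[2-fluoro-4-methoxy-6-((S)-p-tolylsulfinyl)benzyl]-6-methoxy-2-(4-methoxyphenyl)-2,3-dihydrobenzofuran
Conditions: Et3SiH, CF3CO2H, CH2Cl2, −20 → 0 °C
Reagents that add atoms: none
Why: Ionic hydrogenation, in which the doubly benzylic cation stabilised by the para-methoxy group forms far more readily than any cation from the C2–O1 bond of ring C and is reduced by the silane.

Step 10
Reactants: 21 fluoro sulfinyl diarylmethane; 15 4-methoxybenzaldehyde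
Product: 24 (2S,3S)-3-[(2R,3R)-3-(3,5-dimethoxyphenyl)-6-methoxy-2-(4-methoxyphenyl)-2,3-dihydrobenzofuran-4-yl]-6-methoxy-2-(4-methoxyphenyl)-4-[(S)-p-tolylsulfinyl]-2,3-dihydrobenzofuran, via benzylic lithium 22 (not isolated), via lithium alkoxide 23 (not isolated)
Conditions: LiN(i-Pr)2 (1.05 equiv), THF, −78 °C; 15, −78 °C; then DMPU, −78 → 60 °C
Reagents that add atoms: none
Why: LiN(i-Pr)2 removes a proton from the CH2 group of 21, which the ortho-sulfinyl group and two aryl rings make the most acidic and best-directed site, to give chelated benzylic lithium 22; 22 adds to the C=O of 15 (bond C2–C3) and, once DMPU is added and the mixture is warmed, alkoxide O1 of 23 displaces fluoride at C7a (bond O1–C7a). This is a domino of two known reaction types, the addition of ortho-sulfinyl benzylic carbanions to aldehydes and the intramolecular SNAr etherification of ortho-fluoroaryl alkoxides, and amounts to a formal (3+2) annulation of the C3–C3a–C7a unit with the C2=O1 unit. The furan ring of ring B closes by 5-exo-trig addition–elimination of O1 at the aromatic carbon C7a, which the fluorine itself and the meta sulfinyl group activate. C3 is controlled by the (S)-sulfinyl auxiliary: lithium bridges C3 and the sulfinyl oxygen, the ring C aryl group turns away from the p-tolyl group and the aldehyde is delivered with retention on the face of the sulfur lone pair, which gives 3S; C2 follows from the lithium-bridged addition transition state that keeps the anisyl group anti to the ring C aryl group and from the faster closure of the trans-leading alkoxide, so the 2S,3S trans ring should result. The step needs site selectivity in the deprotonation (CH2 of 21 against C3–H of ring C and the aryl C–H next to fluorine), secured by the sulfinyl group, which sits only on the new ring, and by the use of barely more than one equivalent of amide, so that no base able to remove C3–H of a closed ring is left on warming. It also needs ring closure to outrun retro-addition, which the irreversible loss of lithium fluoride should secure.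

Step 11
Reactants: 24 ring C–ring B sulfoxide; 6 (R)-2-fluoro-4-methoxy-6-(p-tolylsulfinyl)benzaldehyde
Product: 26 {(2S,3S)-3-[(2R,3R)-3-(3,5-dimethoxyphenyl)-6-methoxy-2-(4-methoxyphenyl)-2,3-dihydrobenzofuran-4-yl]-6-methoxy-2-(4-methoxyphenyl)-2,3-dihydrobenzofuran-4-yl}[2-fluoro-4-methoxy-6-((R)-p-tolylsulfinyl)phenyl]methanol (both carbinol epimers), via arylmagnesium chloride 25 (not isolated)
Conditions: i-PrMgCl·LiCl (1.05 equiv), THF, −50 °C; then 6, −50 → 0 °C; aq. NH4Cl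
Reagents that add atoms: none
Why: Sulfoxide–magnesium exchange at C4 of ring B and addition of the aryl Grignard reagent to the aldehyde, as in step 8.

Step 12
Reactants: 26 diaryl carbinol
Product: 27 (2S,3S)-3-[(2R,3R)-3-(3,5-dimethoxyphenyl)-6-methoxy-2-(4-methoxyphenyl)-2,3-dihydrobenzofuran-4-yl]-4-[2-fluoro-4-methoxy-6-((R)-p-tolylsulfinyl)benzyl]-6-methoxy-2-(4-methoxyphenyl)-2,3-dihydrobenzofuran
Conditions: Et3SiH, CF3CO2H, CH2Cl2, −20 → 0 °C
Reagents that add atoms: none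
Why: Ionic hydrogenation of the doubly benzylic carbinol as in step 9, the two dihydrobenzofuran rings being much harder to ionise.

Step 13
Reactants: 27 fluoro sulfinyl diarylmethane; 15 4-methoxybenzaldehyde
Product: 30 (2R,3R)-3-{(2S,3S)-3-[(2R,3R)-3-(3,5-dimethoxyphenyl)-6-methoxy-2-(4-methoxyphenyl)-2,3-dihydrobenzofuran-4-yl]-6-methoxy-2-(4-methoxyphenyl)-2,3-dihydrobenzofuran-4-yl}-6-methoxy-2-(4-methoxyphenyl)-4-[(R)-p-tolylsulfinyl]-2,3-dihydrobenzofuran, via benzylic lithium 28 (not isolated), via lithium alkoxide 29 (not isolated)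
Conditions: LiN(i-Pr)2 (1.05 equiv), THF, −78 °C; 15, −78 °C; then DMPU, −78 → 60 °C
Reagents that add atoms: none
Why: Same domino as in step 10, closing ring A; the (R)-sulfinyl group should set C3 of ring A as R and the trans C2 centre follows as in step 10.

Step 14
Reactants: 30 tris(dihydrobenzofuran) sulfoxide
Product: 32 the 4-carbaldehyde of ring A (30 with CHO in place of the sulfinyl group), via arylmagnesium chloride 31 (not isolated)
Conditions: i-PrMgCl·LiCl, THF, −50 °C; DMF, → 0 °C; aq. NH4Cl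
Reagents that add atoms: DMF, CN(C)C=O
Why: Sulfoxide–magnesium exchange removes the auxiliary and formylation of the aryl Grignard reagent installs the one-carbon handle at C4 of ring A.

Step 15
Reactants: 32 ring A aldehyde; 33 diethyl (3,4-dimethoxybenzyl)phosphonate
Product: 34 decamethyl ether of the target, with (E)-2-(3,4-dimethoxyphenyl)ethenyl at C4 of ring A
Conditions: NaH, THF, 0 °C → rt
Reagents that add atoms: none
Why: Horner–Wadsworth–Emmons olefination with a benzylic phosphonate should give the E-stilbene, and the phosphonate anion is too weak a base to touch C3–H of the rings.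

Step 16
Reactants: 34 decamethyl ether
Product: 35 target compound CNP0099535.1
Conditions: BBr3 (excess), CH2Cl2, −78 °C → rt; MeOH then H2O
Reagents that add atoms: none
Why: Lewis acid cleavage of all ten aryl methyl ethers; the acidic medium also equilibrates C2 of each ring to the more stable trans arrangement, while C3 is not affected.

Compound list
1 | 1-bromo-3-fluoro-5-methoxybenzene | COc1cc(F)cc(Br)c1 | starting material
2 | (3-fluoro-5-methoxyphenyl)magnesium bromide | COc1cc(F)cc([Mg]Br)c1 | intermediate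
3 | (1S,2R,5S)-menthyl (R)-4-methylbenzenesulfinate | C[C@H]1CC[C@@H]([C@H](C1)O[S@@](=O)c1ccc(C)cc1)C(C)C | starting material
4 | (R)-1-fluoro-3-methoxy-5-(p-tolylsulfinyl)benzene | COc1cc(F)cc(c1)[S@](=O)c1ccc(C)cc1 | intermediate
5 | [2-fluoro-4-methoxy-6-((R)-p-tolylsulfinyl)phenyl]magnesium chloride | COc1cc(F)c([Mg]Cl)c(c1)[S@](=O)c1ccc(C)cc1 | intermediate
6 | (R)-2-fluoro-4-methoxy-6-(p-tolylsulfinyl)benzaldehyde | COc1cc(F)c(C=O)c(c1)[S@](=O)c1ccc(C)cc1 | intermediate
7 | (1R,2S,5R)-menthyl (S)-4-methylbenzenesulfinate | C[C@@H]1CC[C@H]([C@@H](C1)O[S@](=O)c1ccc(C)cc1)C(C)C | starting material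
8 | (S)-1-fluoro-3-methoxy-5-(p-tolylsulfinyl)benzene | COc1cc(F)cc(c1)[S@@](=O)c1ccc(C)cc1 | intermediate
9 | [2-fluoro-4-methoxy-6-((S)-p-tolylsulfinyl)phenyl]magnesium chloride | COc1cc(F)c([Mg]Cl)c(c1)[S@@](=O)c1ccc(C)cc1 | intermediate
10 | (S)-2-fluoro-4-methoxy-6-(p-tolylsulfinyl)benzaldehyde | COc1cc(F)c(C=O)c(c1)[S@@](=O)c1ccc(C)cc1 | intermediate
11 | 3,5-dimethoxybenzyl bromide | COc1cc(CBr)cc(OC)c1 | starting material
12 | [2-fluoro-4-methoxy-6-((R)-p-tolylsulfinyl)phenyl]lithium | COc1cc(F)c([Li])c(c1)[S@](=O)c1ccc(C)cc1 | intermediate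
13 | [2-fluoro-4-methoxy-6-((R)-p-tolylsulfinyl)phenyl]zinc chloride | COc1cc(F)c([Zn]Cl)c(c1)[S@](=O)c1ccc(C)cc1 | intermediate
14 | (R)-2-(3,5-dimethoxybenzyl)-1-fluoro-5-methoxy-3-(p-tolylsulfinyl)benzene | COc1cc(OC)cc(Cc2c(F)cc(OC)cc2[S@](=O)c2ccc(C)cc2)c1 | intermediate
15 | 4-methoxybenzaldehyde | COc1ccc(C=O)cc1 | starting material
16 | sulfinyl-chelated benzylic lithium from 14 (lithium on the carbon that becomes C3 of ring C) | Cc1ccc(cc1)[S@@](=O)c1cc(OC)cc(F)c1[C@@H](c1cc(OC)cc(OC)c1)[Li] | intermediate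
17 | lithium (1R,2R)-2-(3,5-dimethoxyphenyl)-2-[2-fluoro-4-methoxy-6-((R)-p-tolylsulfinyl)phenyl]-1-(4-methoxyphenyl)ethan-1-olate | Cc1ccc(cc1)[S@@](=O)c1cc(OC)cc(F)c1[C@@H](c1cc(OC)cc(OC)c1)[C@H](c1ccc(OC)cc1)O[Li] | intermediate
18 | (2R,3R)-3-(3,5-dimethoxyphenyl)-6-methoxy-2-(4-methoxyphenyl)-4-[(R)-p-tolylsulfinyl]-2,3-dihydrobenzofuran (ring C sulfoxide) | Cc1ccc(cc1)[S@@](=O)c1cc(OC)cc2c1[C@@H](c1cc(OC)cc(OC)c1)[C@H](c1ccc(OC)cc1)O2 | intermediate
19 | [(2R,3R)-3-(3,5-dimethoxyphenyl)-6-methoxy-2-(4-methoxyphenyl)-2,3-dihydrobenzofuran-4-yl]magnesium chloride | Cl[Mg]c1cc(OC)cc2c1[C@@H](c1cc(OC)cc(OC)c1)[C@H](c1ccc(OC)cc1)O2 | intermediate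
20 | [(2R,3R)-3-(3,5-dimethoxyphenyl)-6-methoxy-2-(4-methoxyphenyl)-2,3-dihydrobenzofuran-4-yl][2-fluoro-4-methoxy-6-((S)-p-tolylsulfinyl)phenyl]methanol, both carbinol epimers | Cc1ccc(cc1)[S@](=O)c1cc(OC)cc(F)c1C(O)c1cc(OC)cc2c1[C@@H](c1cc(OC)cc(OC)c1)[C@H](c1ccc(OC)cc1)O2 | intermediate
21 | (2R,3R)-3-(3,5-dimethoxyphenyl)-4-[2-fluoro-4-methoxy-6-((S)-p-tolylsulfinyl)benzyl]-6-methoxy-2-(4-methoxyphenyl)-2,3-dihydrobenzofuran | Cc1ccc(cc1)[S@](=O)c1cc(OC)cc(F)c1Cc1cc(OC)cc2c1[C@@H](c1cc(OC)cc(OC)c1)[C@H](c1ccc(OC)cc1)O2 | intermediate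
22 | sulfinyl-chelated benzylic lithium from 21 (lithium on the carbon that becomes C3 of ring B) | Cc1ccc(cc1)[S@](=O)c1cc(OC)cc(F)c1[C@@H]([Li])c1cc(OC)cc2c1[C@@H](c1cc(OC)cc(OC)c1)[C@H](c1ccc(OC)cc1)O2 | intermediate
23 | lithium (1S,2S)-2-[(2R,3R)-3-(3,5-dimethoxyphenyl)-6-methoxy-2-(4-methoxyphenyl)-2,3-dihydrobenzofuran-4-yl]-2-[2-fluoro-4-methoxy-6-((S)-p-tolylsulfinyl)phenyl]-1-(4-methoxyphenyl)ethan-1-olate | Cc1ccc(cc1)[S@](=O)c1cc(OC)cc(F)c1[C@@H]([C@H](O[Li])c1ccc(OC)cc1)c1cc(OC)cc2c1[C@@H](c1cc(OC)cc(OC)c1)[C@H](c1ccc(OC)cc1)O2 | intermediate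
24 | (2S,3S)-3-[(2R,3R)-3-(3,5-dimethoxyphenyl)-6-methoxy-2-(4-methoxyphenyl)-2,3-dihydrobenzofuran-4-yl]-6-methoxy-2-(4-methoxyphenyl)-4-[(S)-p-tolylsulfinyl]-2,3-dihydrobenzofuran (ring C–ring B sulfoxide) | COc1ccc([C@H]2Oc3cc(OC)cc([S@@](=O)c4ccc(C)cc4)c3[C@@H]2c2cc(OC)cc3c2[C@@H](c2cc(OC)cc(OC)c2)[C@H](c2ccc(OC)cc2)O3)cc1 | intermediate
25 | arylmagnesium chloride from 24 (MgCl at C4 of ring B) | COc1ccc([C@H]2Oc3cc(OC)cc([Mg]Cl)c3[C@@H]2c2cc(OC)cc3c2[C@@H](c2cc(OC)cc(OC)c2)[C@H](c2ccc(OC)cc2)O3)cc1 | intermediate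
26 | {(2S,3S)-3-[(2R,3R)-3-(3,5-dimethoxyphenyl)-6-methoxy-2-(4-methoxyphenyl)-2,3-dihydrobenzofuran-4-yl]-6-methoxy-2-(4-methoxyphenyl)-2,3-dihydrobenzofuran-4-yl}[2-fluoro-4-methoxy-6-((R)-p-tolylsulfinyl)phenyl]methanol, both carbinol epimers | COc1ccc([C@H]2Oc3cc(OC)cc(C(O)c4c(F)cc(OC)cc4[S@](=O)c4ccc(C)cc4)c3[C@@H]2c2cc(OC)cc3c2[C@@H](c2cc(OC)cc(OC)c2)[C@H](c2ccc(OC)cc2)O3)cc1 | intermediate
27 | (2S,3S)-3-[(2R,3R)-3-(3,5-dimethoxyphenyl)-6-methoxy-2-(4-methoxyphenyl)-2,3-dihydrobenzofuran-4-yl]-4-[2-fluoro-4-methoxy-6-((R)-p-tolylsulfinyl)benzyl]-6-methoxy-2-(4-methoxyphenyl)-2,3-dihydrobenzofuran | COc1ccc([C@H]2Oc3cc(OC)cc(Cc4c(F)cc(OC)cc4[S@](=O)c4ccc(C)cc4)c3[C@@H]2c2cc(OC)cc3c2[C@@H](c2cc(OC)cc(OC)c2)[C@H](c2ccc(OC)cc2)O3)cc1 | intermediate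
28 | sulfinyl-chelated benzylic lithium from 27 (lithium on the carbon that becomes C3 of ring A) | COc1ccc([C@H]2Oc3cc(OC)cc([C@@H]([Li])c5c(F)cc(OC)cc5[S@](=O)c6ccc(C)cc6)c3[C@@H]2c2cc(OC)cc3c2[C@@H](c2cc(OC)cc(OC)c2)[C@H](c2ccc(OC)cc2)O3)cc1 | intermediate
29 | lithium (1R,2R)-alkoxide from 28 and 15 (open precursor of ring A: O on the carbon bearing 4-methoxyphenyl, next to the carbon bearing the ring B unit and the fluoro sulfinyl aryl group) | COc1ccc([C@H]2Oc3cc(OC)cc([C@@H]([C@@H](O[Li])c4ccc(OC)cc4)c5c(F)cc(OC)cc5[S@](=O)c6ccc(C)cc6)c3[C@@H]2c2cc(OC)cc3c2[C@@H](c2cc(OC)cc(OC)c2)[C@H](c2ccc(OC)cc2)O3)cc1 | intermediate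
30 | (2R,3R)-3-{(2S,3S)-3-[(2R,3R)-3-(3,5-dimethoxyphenyl)-6-methoxy-2-(4-methoxyphenyl)-2,3-dihydrobenzofuran-4-yl]-6-methoxy-2-(4-methoxyphenyl)-2,3-dihydrobenzofuran-4-yl}-6-methoxy-2-(4-methoxyphenyl)-4-[(R)-p-tolylsulfinyl]-2,3-dihydrobenzofuran | COc1ccc([C@H]2Oc3cc(OC)cc([C@@H]4c5c([S@](=O)c6ccc(C)cc6)cc(OC)cc5O[C@H]4c4ccc(OC)cc4)c3[C@@H]2c2cc(OC)cc3c2[C@@H](c2cc(OC)cc(OC)c2)[C@H](c2ccc(OC)cc2)O3)cc1 | intermediate
31 | arylmagnesium chloride from 30 (MgCl at C4 of ring A) | COc1ccc([C@H]2Oc3cc(OC)cc([C@@H]4c5c([Mg]Cl)cc(OC)cc5O[C@H]4c4ccc(OC)cc4)c3[C@@H]2c2cc(OC)cc3c2[C@@H](c2cc(OC)cc(OC)c2)[C@H](c2ccc(OC)cc2)O3)cc1 | intermediate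
32 | ring A 4-carbaldehyde (30 with CHO in place of the sulfinyl group) | COc1ccc([C@H]2Oc3cc(OC)cc([C@@H]4c5c(C=O)cc(OC)cc5O[C@H]4c4ccc(OC)cc4)c3[C@@H]2c2cc(OC)cc3c2[C@@H](c2cc(OC)cc(OC)c2)[C@H](c2ccc(OC)cc2)O3)cc1 | intermediate
33 | diethyl (3,4-dimethoxybenzyl)phosphonate | CCOP(=O)(Cc1ccc(OC)c(OC)c1)OCC | starting material
34 | decamethyl ether of the target (all ten hydroxyl groups as methyl ethers, E-stilbene) | COc1ccc([C@H]2Oc3cc(OC)cc([C@@H]4c5c(/C=C/c6ccc(OC)c(OC)c6)cc(OC)cc5O[C@H]4c4ccc(OC)cc4)c3[C@@H]2c2cc(OC)cc3c2[C@@H](c2cc(OC)cc(OC)c2)[C@H](c2ccc(OC)cc2)O3)cc1 | intermediate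
35 | CNP0099535.1 | Oc1ccc([C@H]2Oc3cc(O)cc([C@@H]4c5c(/C=C/c6ccc(O)c(O)c6)cc(O)cc5O[C@H]4c4ccc(O)cc4)c3[C@@H]2c2cc(O)cc3c2[C@@H](c2cc(O)cc(O)c2)[C@H](c2ccc(O)cc2)O3)cc1 | target

Total step count: 16. Longest linear sequence: 13 steps (1, 2, 6, 7, 8, 9, 10, 11, 12, 13, 14, 15, 16).

Steps most likely to fail

1. Step 10 (the same applies to steps 7 and 13). The lithium alkoxide may revert to carbanion and aldehyde before fluoride is displaced, which would erode the facial selectivity at C3; the displacement of fluoride from the electron-rich ring may also be slow. Fallback, from 21 back to 24, with the two bonds made in separate known steps: the lithiated diarylmethane (LiN(i-Pr)2, 2 equiv) is acylated with methyl 4-methoxybenzoate to give ketone F1, whose C3 epimers interconvert. Ruthenium-catalysed asymmetric transfer hydrogenation under dynamic kinetic resolution (RuCl(p-cymene)[(S,S)-TsDPEN], HCO2H/Et3N) then gives the (1S,2S)-alcohol F2. Treatment with KN(SiMe3)2 and 18-crown-6 in THF closes ring B by displacement of fluoride and returns to 24.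

2. Step 9 (the same applies to step 12). The sulfinyl oxygen may capture the benzylic cation; the resulting alkoxysulfonium ion could be reduced to the sulfide or lose its sulfur configuration, and reductive opening of ring C at C2–O1 could compete. Fallback, from 18 back to 21, with no cation: sulfoxide–magnesium exchange on 18 (i-PrMgCl·LiCl) and quenching with DMF gives the ring C aldehyde F3. NaBH4 gives benzylic alcohol F4 and PBr3 gives benzylic bromide F5. Sulfoxide 8 is lithiated by Li(TMP) in the presence of ZnCl2·2LiCl, as in step 6, to give aryllithium F6 and from it arylzinc chloride F7. Negishi coupling of F5 with F7 (Pd(PPh3)4, THF, 50 °C) gives 21.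

3. Step 16. Lewis-acid-induced cyclisation or oligomerisation of the electron-rich stilbene may occur, and cleavage of ten methyl ethers may be incomplete. Fallback, from 32 to 35, with the demethylation moved ahead of the olefination: BBr3 on aldehyde 32, which carries no alkene, gives octaphenol aldehyde F8. TBSCl and imidazole give octakis(silyl ether) F9. Horner–Wadsworth–Emmons reaction (LiN(SiMe3)2, THF, −78 °C → rt) with the known silyl-protected phosphonate F10 gives the deca(silyl ether) stilbene F11. HF·pyridine then gives 35.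

Further compounds
F1 | step 10 | 2-[(2R,3R)-3-(3,5-dimethoxyphenyl)-6-methoxy-2-(4-methoxyphenyl)-2,3-dihydrobenzofuran-4-yl]-2-[2-fluoro-4-methoxy-6-((S)-p-tolylsulfinyl)phenyl]-1-(4-methoxyphenyl)ethanone, epimers at C2 of the ethanone | Cc1ccc(cc1)[S@](=O)c1cc(OC)cc(F)c1C(C(=O)c1ccc(OC)cc1)c1cc(OC)cc2c1[C@@H](c1cc(OC)cc(OC)c1)[C@H](c1ccc(OC)cc1)O2
F2 | step 10 | (1S,2S)-2-[(2R,3R)-3-(3,5-dimethoxyphenyl)-6-methoxy-2-(4-methoxyphenyl)-2,3-dihydrobenzofuran-4-yl]-2-[2-fluoro-4-methoxy-6-((S)-p-tolylsulfinyl)phenyl]-1-(4-methoxyphenyl)ethanol | Cc1ccc(cc1)[S@](=O)c1cc(OC)cc(F)c1[C@@H]([C@H](O)c1ccc(OC)cc1)c1cc(OC)cc2c1[C@@H](c1cc(OC)cc(OC)c1)[C@H](c1ccc(OC)cc1)O2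
F3 | step 9 | (2R,3R)-3-(3,5-dimethoxyphenyl)-6-methoxy-2-(4-methoxyphenyl)-2,3-dihydrobenzofuran-4-carbaldehyde | O=Cc1cc(OC)cc2c1[C@@H](c1cc(OC)cc(OC)c1)[C@H](c1ccc(OC)cc1)O2
F4 | step 9 | [(2R,3R)-3-(3,5-dimethoxyphenyl)-6-methoxy-2-(4-methoxyphenyl)-2,3-dihydrobenzofuran-4-yl]methanol | OCc1cc(OC)cc2c1[C@@H](c1cc(OC)cc(OC)c1)[C@H](c1ccc(OC)cc1)O2
F5 | step 9 | (2R,3R)-4-(bromomethyl)-3-(3,5-dimethoxyphenyl)-6-methoxy-2-(4-methoxyphenyl)-2,3-dihydrobenzofuran | BrCc1cc(OC)cc2c1[C@@H](c1cc(OC)cc(OC)c1)[C@H](c1ccc(OC)cc1)O2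
F6 | step 9 | [2-fluoro-4-methoxy-6-((S)-p-tolylsulfinyl)phenyl]lithium | COc1cc(F)c([Li])c(c1)[S@@](=O)c1ccc(C)cc1
F7 | step 9 | [2-fluoro-4-methoxy-6-((S)-p-tolylsulfinyl)phenyl]zinc chloride | COc1cc(F)c([Zn]Cl)c(c1)[S@@](=O)c1ccc(C)cc1
F8 | step 16 | octaphenol aldehyde (32 with all eight methyl ethers cleaved) | Oc1ccc([C@H]2Oc3cc(O)cc([C@@H]4c5c(C=O)cc(O)cc5O[C@H]4c4ccc(O)cc4)c3[C@@H]2c2cc(O)cc3c2[C@@H](c2cc(O)cc(O)c2)[C@H](c2ccc(O)cc2)O3)cc1
F9 | step 16 | octakis(tert-butyldimethylsilyl) ether of F8 | CC(C)(C)[Si](C)(C)Oc1ccc([C@H]2Oc3cc(O[Si](C)(C)C(C)(C)C)cc([C@@H]4c5c(C=O)cc(O[Si](C)(C)C(C)(C)C)cc5O[C@H]4c4ccc(O[Si](C)(C)C(C)(C)C)cc4)c3[C@@H]2c2cc(O[Si](C)(C)C(C)(C)C)cc3c2[C@@H](c2cc(O[Si](C)(C)C(C)(C)C)cc(O[Si](C)(C)C(C)(C)C)c2)[C@H](c2ccc(O[Si](C)(C)C(C)(C)C)cc2)O3)cc1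
F10 | step 16 | diethyl [3,4-bis(tert-butyldimethylsilyloxy)benzyl]phosphonate | CCOP(=O)(Cc1ccc(O[Si](C)(C)C(C)(C)C)c(O[Si](C)(C)C(C)(C)C)c1)OCC
F11 | step 16 | deca(tert-butyldimethylsilyl) ether of the target | CC(C)(C)[Si](C)(C)Oc1ccc([C@H]2Oc3cc(O[Si](C)(C)C(C)(C)C)cc([C@@H]4c5c(/C=C/c6ccc(O[Si](C)(C)C(C)(C)C)c(O[Si](C)(C)C(C)(C)C)c6)cc(O[Si](C)(C)C(C)(C)C)cc5O[C@H]4c4ccc(O[Si](C)(C)C(C)(C)C)cc4)c3[C@@H]2c2cc(O[Si](C)(C)C(C)(C)C)cc3c2[C@@H](c2cc(O[Si](C)(C)C(C)(C)C)cc(O[Si](C)(C)C(C)(C)C)c2)[C@H](c2ccc(O[Si](C)(C)C(C)(C)C)cc2)O3)cc1
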